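**Retrosynthetic overview**
- Sophoranone comes from its bis-MOM ether by acid deprotection in the last step; C2 is not touched.
- The C2–aryl bond and the single stereocentre (2S) are made together by a Rh-catalysed enantioselective 1,4-addition of a 4-(MOMO)-3,5-diprenylphenylboronic acid to 7-(MOMO)-8-prenylchromone (the proposed new step).
- The chromone comes from 2,4-dihydroxyacetophenone: C3 iodination, 4-O-MOM, Stille prenylation, enaminone formation and ring closure.
- The boronic acid comes from 4-bromophenol: ortho-diiodination, MOM protection, two I/Mg exchange–Cu-catalysed prenylations, then Br/Li exchange and borylation.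
- Ring order: rings A and B are bought as benzenoids; the pyranone ring C is closed at the chromone stage and becomes the chiral flavanone ring in the key step.

Assumption: simple group-donating reagents (MOMCl, prenyl donors, DMF-DMA, borate, iodinating agents) are listed as reagents with SMILES and are not numbered; only substrates, intermediates and the target carry numbers.

**Step 1**
Reactants: 1, 2,4-dihydroxyacetophenone
Product: 2, 1-(2,4-dihydroxy-3-iodophenyl)ethan-1-one
Conditions: I2, HIO3, EtOH/H2O, 40 °C
Reagents that add atoms: iodine, II; iodic acid, O[I](=O)=O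
Why: Electrophilic aromatic iodination goes to C3, the position activated by both hydroxyls, and the isomer is confirmed by two ortho-coupled aromatic doublets in the 1H NMR.

**Step 2**
Reactants: 2
Product: 3, 1-[2-hydroxy-3-iodo-4-(methoxymethoxy)phenyl]ethan-1-one
Conditions: MOMCl (1.1 equiv), K2CO3, acetone, 0 °C → rt
Reagents that add atoms: chloromethyl methyl ether, COCCl
Why: Williamson-type O-alkylation is selective for the more acidic 4-OH because the 2-OH is hydrogen-bonded to the ketone.

**Step 3**
Reactants: 3
Product: 4, 1-[2-hydroxy-4-(methoxymethoxy)-3-(3-methylbut-2-en-1-yl)phenyl]ethan-1-one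
Conditions: tributyl(prenyl)stannane (1.3 equiv), Pd(PPh3)4 (5 mol %), DMF, 90 °C
Reagents that add atoms: tributyl(3-methylbut-2-en-1-yl)stannane, CCCC[Sn](CCCC)(CCCC)CC=C(C)C
Why: Stille coupling of the aryl iodide, where reductive elimination from the aryl(η3-prenyl)Pd intermediate at the unhindered CH2 terminus gives the linear prenyl group, and the chelated phenol, ketone and MOM ether are tolerated.

**Step 4**
Reactants: 4
Product: 5, (E)-3-(dimethylamino)-1-[2-hydroxy-4-(methoxymethoxy)-3-(3-methylbut-2-en-1-yl)phenyl]prop-2-en-1-one
Conditions: DMF-DMA (3 equiv), toluene, 95 °C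
Reagents that add atoms: N,N-dimethylformamide dimethyl acetal, COC(OC)N(C)C
Why: Condensation of the methyl ketone with the amide acetal gives the enaminone under neutral conditions that leave the MOM and prenyl groups alone.

**Step 5**
Reactants: 5
Product: 6, 7-(methoxymethoxy)-8-(3-methylbut-2-en-1-yl)-4H-chromen-4-one
Conditions: TsOH·H2O (1.0 equiv), CH2Cl2, 0 °C → rt
Reagents that add atoms: none
Why: Acid-promoted 6-endo addition–elimination (phenol O onto the protonated vinylogous amide, loss of Me2NH) closes the chromone ring, and the released amine buffers the acid so the MOM acetal and prenyl alkene survive.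

**Step 6**
Reactants: 7, 4-bromophenol
Product: 8, 4-bromo-2,6-diiodophenol
Conditions: NIS (2.1 equiv), TsOH·H2O (10 mol %), MeCN, rt
Reagents that add atoms: N-iodosuccinimide, O=C1CCC(=O)N1I
Why: Electrophilic iodination of a para-blocked phenol can only occur at the two ortho positions.

**Step 7**
Reactants: 8
Product: 9, 5-bromo-1,3-diiodo-2-(methoxymethoxy)benzene
Conditions: MOMCl (1.3 equiv), K2CO3, acetone, rt
Reagents that add atoms: chloromethyl methyl ether, COCCl
Why: O-alkylation of the acidic diiodophenoxide with the small, reactive MOMCl proceeds despite the two ortho iodines.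

**Step 8**
Reactants: 9
Product: 10, 5-bromo-1-iodo-2-(methoxymethoxy)-3-(3-methylbut-2-en-1-yl)benzene
Conditions: i-PrMgCl·LiCl (1.05 equiv), THF, −40 °C; then CuBr·SMe2 (10 mol %), prenyl bromide (1.2 equiv), −40 → 0 °C
Reagents that add atoms: 1-bromo-3-methylbut-2-ene, CC(C)=CCBr
Why: Iodine–magnesium exchange is selective for C–I over C–Br and is assisted by the ortho OMOM group, and Cu-catalysed allylic substitution at the primary carbon of prenyl bromide gives the linear prenyl arene.

**Step 9**
Reactants: 10
Product: 11, 5-bromo-2-(methoxymethoxy)-1,3-bis(3-methylbut-2-en-1-yl)benzene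
Conditions: i-PrMgCl·LiCl (1.1 equiv), THF, −30 °C; then CuBr·SMe2 (10 mol %), prenyl bromide (1.3 equiv), −30 → 0 °C
Reagents that add atoms: 1-bromo-3-methylbut-2-ene, CC(C)=CCBr
Why: This repeats the step 8 exchange–allylation on the remaining iodide, and the electron-rich C–Br bond para to OMOM is inert to i-PrMgCl at this temperature.

**Step 10**
Reactants: 11
Product: 12, [4-(methoxymethoxy)-3,5-bis(3-methylbut-2-en-1-yl)phenyl]boronic acid
Conditions: n-BuLi (1.1 equiv), THF, −78 °C; B(Oi-Pr)3 (1.5 equiv), −78 °C → rt; aq NH4Cl
Reagents that add atoms: triisopropyl borate, CC(C)OB(OC(C)C)OC(C)C; water, O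
Why: Bromine–lithium exchange at −78 °C is much faster than benzylic/allylic deprotonation, and borate trapping followed by mild hydrolysis gives the boronic acid with the MOM ether intact.

**Step 11 (key step)**
Reactants: 6, 7-(methoxymethoxy)-8-prenylchromen-4-one; 12, [4-(methoxymethoxy)-3,5-diprenylphenyl]boronic acid (2 equiv)
Product: 13, (2S)-7-(methoxymethoxy)-2-[4-(methoxymethoxy)-3,5-bis(3-methylbut-2-en-1-yl)phenyl]-8-(3-methylbut-2-en-1-yl)-2,3-dihydro-4H-chromen-4-one
Conditions: [Rh(OH)(cod)]2 (2.5 mol %), (S)-MeO-F12-BIPHEP (5.5 mol %), toluene/H2O (10:1), 50 °C, no added base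
Reagents that add atoms: none (the aryl group comes from reactant 12; water supplies only the C3 hydrogen)
Why: Proposed new method: Rh(I)/chiral bisphosphine 1,4-arylation is proposed here for a substrate pair on which it has not been shown — a donor-substituted 7-acetal-oxy, 8-allyl-type chromone and an electron-rich arylboronic acid carrying two prenyl chains, with three free trisubstituted alkenes present — and the closest known reaction is the Hayashi–Miyaura asymmetric addition of simple arylboronic acids to unprenylated chromones; mechanistically, Ar–B transmetalates to Rh–OH (the boron has both ortho positions free), the chromone C2=C3 inserts into Ar–Rh with aryl delivered to the C2 Re face inside the chiral pocket (this sets 2S; the (S)-ligand is predicted by analogy with cyclic enones, and the antipode is used if a model run shows the opposite sense), water protonates the oxa-π-allyl Rh enolate irreversibly, the electron-poor ligand compensates for the deactivated enone, the prenyl alkenes are too hindered to bind or insert at Rh(I), and base-free conditions prevent retro-oxa-Michael racemisation.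

**Step 12**
Reactants: 13
Product: 14, sophoranone, (2S)-7-hydroxy-2-[4-hydroxy-3,5-bis(3-methylbut-2-en-1-yl)phenyl]-8-(3-methylbut-2-en-1-yl)-2,3-dihydro-4H-chromen-4-one
Conditions: 3 M aq HCl/MeOH/THF, 40 °C, stopped at full conversion
Reagents that add atoms: none
Why: Acid-catalysed acetal hydrolysis removes both MOM groups without base, so the base-mediated ring-opening that would scramble C2 is avoided, and dilute acid at 40 °C keeps chroman formation from the ortho-prenyl phenols to a minimum.

**Compound list**
1 | 2,4-dihydroxyacetophenone | CC(=O)c1ccc(O)cc1O | starting material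
2 | 1-(2,4-dihydroxy-3-iodophenyl)ethan-1-one | CC(=O)c1ccc(O)c(I)c1O | intermediate
3 | 1-[2-hydroxy-3-iodo-4-(methoxymethoxy)phenyl]ethan-1-one | CC(=O)c1ccc(OCOC)c(I)c1O | intermediate
4 | 1-[2-hydroxy-4-(methoxymethoxy)-3-prenylphenyl]ethan-1-one | CC(=O)c1ccc(OCOC)c(CC=C(C)C)c1O | intermediate
5 | (E)-3-(dimethylamino)-1-[2-hydroxy-4-(methoxymethoxy)-3-prenylphenyl]prop-2-en-1-one | CN(C)/C=C/C(=O)c1ccc(OCOC)c(CC=C(C)C)c1O | intermediate
6 | 7-(methoxymethoxy)-8-prenyl-4H-chromen-4-one | O=c1ccoc2c(CC=C(C)C)c(OCOC)ccc12 | intermediate
7 | 4-bromophenol | Oc1ccc(Br)cc1 | starting material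
8 | 4-bromo-2,6-diiodophenol | Oc1c(I)cc(Br)cc1I | intermediate
9 | 5-bromo-1,3-diiodo-2-(methoxymethoxy)benzene | COCOc1c(I)cc(Br)cc1I | intermediate
10 | 5-bromo-1-iodo-2-(methoxymethoxy)-3-prenylbenzene | COCOc1c(I)cc(Br)cc1CC=C(C)C | intermediate
11 | 5-bromo-2-(methoxymethoxy)-1,3-diprenylbenzene | COCOc1c(CC=C(C)C)cc(Br)cc1CC=C(C)C | intermediate
12 | [4-(methoxymethoxy)-3,5-diprenylphenyl]boronic acid | COCOc1c(CC=C(C)C)cc(B(O)O)cc1CC=C(C)C | intermediate
13 | (2S)-7-(methoxymethoxy)-2-[4-(methoxymethoxy)-3,5-diprenylphenyl]-8-prenylchroman-4-one | CC(C)=CCc1cc([C@@H]2CC(=O)c3ccc(OCOC)c(CC=C(C)C)c3O2)cc(CC=C(C)C)c1OCOC | intermediate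
14 | sophoranone, (2S)-7-hydroxy-2-(4-hydroxy-3,5-diprenylphenyl)-8-prenylchroman-4-one | CC(C)=CCc1cc([C@@H]2CC(=O)c3ccc(O)c(CC=C(C)C)c3O2)cc(CC=C(C)C)c1O | target

**Step count**
Total steps: 12. Longest linear sequence: 7 (steps 1–5, 11, 12; the B-ring branch, steps 6–10, 11, 12, is also 7).

**Three steps most likely to fail**
1. Step 11 (proposed new step). Risks: the 7-alkoxy chromone reacts sluggishly, the electron-rich boronic acid protodeboronates, or the ee or sense of induction is not as predicted.
   Fallback (known chemistry, different bond construction): convert 11 to 4-(methoxymethoxy)-3,5-diprenylbenzaldehyde (n-BuLi, then DMF). Claisen–Schmidt condensation with ketone 4 gives the 2′-hydroxychalcone, and NaOAc/EtOH at reflux cyclises it to racemic 13. Racemic 13 is then resolved by Noyori-type asymmetric transfer hydrogenation (Cp*Rh–TsDPEN, HCO2H/Et3N), with the catalyst antipode chosen so that (2R)-13 is reduced to the cis-flavan-4-ol and (2S)-13 is recovered (50% maximum). Step 12 follows unchanged.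

2. Step 3 (Stille prenylation of the di-ortho-substituted iodide). Risks: slow coupling, protodeiodination, or some reverse-prenyl (γ-coupled) isomer.
   Fallback: install the prenyl group by a sigmatropic route. Alkylate the 4-OH of 1 with 3-chloro-3-methylbut-1-yne, semi-hydrogenate (Lindlar) to the 1,1-dimethylallyl ether, and run a thermal aromatic Claisen rearrangement. The [3,3] shift can only deliver the linear prenyl group, and the C3 isomer is separated from the C5 isomer. 4-O-MOM protection then gives 4.

3. Step 12 (final MOM removal). Risks: acid-catalysed cyclisation of the ortho-prenyl phenols to 2,2-dimethylchromans, or acid-induced erosion at the electron-rich benzylic C2–O bond.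
   Fallback: change the protecting-group strategy so the end-game uses no acid. Carry both phenols as silyl ethers (TIPS on the 7-OH in step 2, TBS on the hindered B-ring phenol in step 7, otherwise the same sequences) and unmask with buffered fluoride (TBAF/AcOH, THF, 0 °C).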